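(The runs are simulated on assumed constants; the scatter is artificial.)

At 8.00 d the theta run had 70.0% of its charge left over, outside target and isomer, in substrate and dormant form, neither of which was read.

| flask | substrate | remark | time |
|---|---|---|---|
| theta | 1.3 M | the very flask that is asked about, followed so far |  |
| gamma | 0.65 M | run made earlier |  |
| flask | 1.3 M |  | 15 d |

| run | time / d | target / % | isomer of the product / % |
|---|---|---|---|
| theta | 1.04 | 25.5 | 2.7 |
| theta | 2.50 | 24.3 | 5.9 |
| theta | 5.00 | 22.7 | 7.4 |
| theta | 8.00 | 22.2 | 7.8 |
| gamma | 1.25 | 24.9 | 2.4 |
| gamma | 4.00 | 21.9 | 7.0 |
| gamma | 6.00 | 23.3 | 7.7 |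
| gamma | 10.0 | 21.8 | 8.1 |

(standard deviation of a reading: 0.5 percentage points)

- the earlier runs were read with a standard deviation of 0.5 percentage points
- reactions considered so far: target <-> isomer of the product; substrate <-> target; substrate <-> dormant form

- how much target there is at 15 d, in percent of the substrate charged
- how much isomer of the product there is at 15 d, in percent of the substrate charged

I needed two times: how fast the isomer approached its plateau, and the asked time. In the theta run target plus isomer stood at 30.2% at 2.50 d and 30.0% at 8.00 d, so I saw no leak from the sum. By 1.04 d nearly all of that sum stood in the theta run, but its isomer had reached a third of the last gamma reading, so I set the filling of the sum aside and followed the isomer's climb. The gamma run, at half the charge, read much the same percentages, so I carried them to the 1.3 M flask. Taking gamma's last isomer reading as plateau, the theta reading at 2.50 d gave a half-life of approach (a relaxation half-life) of 1.33 d. Against it stood the asked 15 d, and their ratio, the count of half-lives elapsed, was 11.3. By this reckoning the gap to that plateau came to 0.0033 percentage points, far below the scatter. So I committed to 8.10% isomer and, averaging the late readings, 22.4% target.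

The forecast gave 8.1% isomer and 21.9% target, lower than mine, “with ranges widened slightly on the low side for a possible slow leak”.

The flask gave 22.9% target and 8.23% isomer.

    target ⇌ isomer of the product (K = 0.360, k = 1.70 × 10⁻⁶ s⁻¹)
    substrate ⇌ target (K = 1.10, k = 1.10 × 10⁻⁵ s⁻¹)
    substrate ⇌ dormant form (K = 2.30, k = 1.80 × 10⁻⁵ s⁻¹)

At my count of 11.3 half-lives the flask stood 0.03 points below the 8.26% isomer it held when left ten times as long. The neighbouring flask differs in one setting: it was read at 6.0 d. Its count is 4.51 half-lives, which leaves a gap of 0.35 points below my plateau and gives 7.75% isomer. That neighbouring flask holds 7.46% isomer.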